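- north-west: solid substrate 5 mM; catalyst 5 µM; run made earlier
- flask: solid substrate 10 mM; catalyst 5.0 µM; time 15 min

north-west run (percent of the solid substrate charged)

| time / s | target / % | isomer of the product A / % |
|---|---|---|
| 10.0 | 0.8 | 0 |
| 20.0 | 3.1 | 0 |
| 30.0 | 4.9 | 0.4 |
| 50.0 | 10.4 | 1.0 |
| 60.0 | 11.5 | 1.4 |
| 90.0 | 17.7 | 4.6 |

(readings scatter by 0.3 percentage points)

- ratio of target to isomer of the product A at 20 s
- ratio of target to isomer of the product A at 15 min
- which of target and isomer of the product A there is more of at 15 min

- solid, in amounts per volume of the solution: solid substrate
- the numbers in the tables scatter by 0.3 percentage points (one standard deviation)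
- reactions considered so far: solid substrate <-> starting material; starting material <-> other conformer; target + catalyst <-> isomer of the product B + catalyst; catalyst + other conformer -> catalyst + isomer of the product A; starting material + catalyst -> catalyst + target
- at the start none of the solid substrate is in solution

Start simply. On catalyst, starting material gives target, other conformer gives isomer A, and target passes reversibly into isomer B. Solid substrate feeds the solution.

1. Balance the catalyst, the smaller charge. Each step returns it, so [catalyst] stays 5.0 µM, as in the north-west run. Target's drain is then pseudo-first-order, with one time constant in both flasks.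
2. Read the north-west slopes. Target climbs 0.0122 mM s⁻¹ from 20.0 s to 50.0 s, then 0.00912 mM s⁻¹ up to 90.0 s, while [target] rises 0.365 mM between midpoints.
3. Divide that rise by the slope's drop, taking the feed as steady: 120 s is the reading for the drain time, the mean life of target at this catalyst charge.
4. Add the drain back: the north-west readings put the making of target at 0.0150 mM s⁻¹. They put the making of isomer A at 0.00450 mM s⁻¹ from 50.0 s to 90.0 s.
5. Assume this feed holds in the flask while solid lasts. The reckoned charge then lasts 8.56 min, and isomer A takes 23.1%.
6. Take the reckoned plateau, 1.80 mM, and decay it until 15 min: the reckoning puts target at 0.717% of the charge, so the reckoned ratio is 0.0310.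
7. Reforge the weak link. That reckoned tail runs to zero, but the step is listed as running both ways, and the readings show no end level for it. Commit to a flask ratio above 0.0310, with isomer A ahead.

The forecast gives 20 at 20 s, 0.5 at 15 min, and isomer of the product A ahead: “Target also drains toward isomer B”.

The flask gives 16.3 at 20 s and 0.206 at 15 min; that last ratio stands above my reckoned 0.0310 and below the forecast's 0.5. At 15 min the flask's lead goes to isomer of the product A, at 21.0% against 4.32% of target.

    solid substrate ⇌ starting material, rate k1*(cs1 - [starting material]) while solid is left; crystals form when [starting material] > cs1 (solubility = 1.70 mM, k = 0.0140 s⁻¹)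
    starting material ⇌ other conformer (K = 1.80, k = 0.0190 s⁻¹)
    target + catalyst ⇌ isomer of the product B + catalyst, rate k3*[catalyst]*[target] forward; the back reaction follows from the equilibrium constant (K = 23.0, k = 1500 M⁻¹ s⁻¹)
    catalyst + other conformer → catalyst + isomer of the product A (k = 4900 M⁻¹ s⁻¹)
    starting material + catalyst → catalyst + target (k = 10000 M⁻¹ s⁻¹)

This flask's 4.32% target at 15.0 min stands 1 percentage point above the 3.29% at 150 min, beside the reckoned tail of 0.717%. Now take the neighbour charged with 0.0020 mM catalyst, holding the reckoned feed. Its reckoned drain time stretches to 300 s, so the reckoning puts [target] at 36.8% of the charge at 8.56 min, and the reckoned tail at 10.1% at 15 min. That neighbour holds 16.6% target at 15.0 min.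

(The runs are simulated with made-up constants.)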